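I began from the late readings. Monday's G stood at 14% after 6.00 h and Saturday's at 7% after 5.00 h, although their first readings were 17% and 19%, and the two flasks differed in nothing but the charge of D.

the same everywhere: X 0.14 M
- Monday's: J 0.112 M; D 0.168 M; run made earlier
- Thursday's: J 0.112 M; D 0.084 M; run made earlier
- Saturday's: J 0.112 M; D 0.34 M; run made earlier
- south-east: J 0.112 M; D 0.168 M (fed, over 80 min); all else is in the flask from the start; the feed brings no volume worth counting; time 6.0 h
- south: J 0.112 M; D 0.168 M; everything together at the start; time 6.0 h
- north-east: J 0.112 M (fed, over 80 min); D 0.168 M; all else is in the flask from the start; the feed brings no volume worth counting; time 6.0 h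
- south-west: J 0.112 M (in portions, 3, over 80 min); D 0.168 M; first portion at the start, last at 80 min; time 6.0 h

- Monday's (time / h: G / %, X / %): 0.417: 17, 0; 1.33: 22, 0; 2.00: 22, 2; 3.00: 19, 1; 5.00: 20, 0; 6.00: 14, 0
- Thursday's (time / h: G / %, X / %): 0.417: 10, 9; 0.667: 13, 0; 1.00: 12, 0; 2.00: 14, 0; 3.00: 17, 0; 5.00: 11, 2
- Saturday's (time / h: G / %, X / %): 0.333: 19, 0; 1.00: 18, 0; 1.50: 12, 0; 2.50: 10, 0; 4.00: 8, 0; 5.00: 7, 0

(readings scatter by 2 percentage points)

- in percentages every species weighs as the X in it: one Z counts as two
- what was read earlier has a scatter of 2 percentage points, one standard deviation
- on the list of suspects stand: D + L -> G; X + J -> L; X + G -> Z; J + G -> E; X + D -> Q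

- the best flask by amount of G, in percent of the X charged; "all alike" if 1.5 percentage points covers them all (south-east / south / north-east / south-west / all alike)
- amount of G at the end, in percent of the X charged, south-east
- amount of G at the end, in percent of the X charged, south
- amount of G at the end, in percent of the X charged, north-east
- amount of G at the end, in percent of the X charged, south-west

I reckoned with what is left rather than what is made. X read 0% at the first reading of both runs. I took it that by then each X had gone either with D to Q or with J to L, which D turns into G. Let a be the share that went through L, the selectivity of X for J over D. Each such X spent one J, and each J remaining can remove one G by J + G. So, as long as D outlasts L and X + G stays small, G at rest is R = 2(a − e), the rest yield, where e is the break-even share, half the J charge counted in X, 40.0%.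

Taken as near rest, Monday's last reading put a at 47.0%. Saturday's D charge was twice Monday's. Scaling the odds of a by that ratio, I got 30.5% for Saturday, less than e. So I expected Monday's G to hold near its reading and Saturday's to keep falling towards zero. By my reckoning south, which has Monday's recipe, should end near 14%. Feeding J should push a below e, and feeding D should lift it above e, with each point of a worth two of G. I put no figure on south-east beyond the ceiling R = 80.0%.

The forecast named south-east as best, with 40% (26% to 55%) there, 16% in south, 3% in north-east and 4% in south-west, on the ground that “Feeding D keeps D low while X reacts”. The flasks gave 68.0% in south-east, 16.8% in south, 0.497% in north-east and 1.24% in south-west, so south-east was best.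

    D + L → G (k = 0.00420 M⁻¹ s⁻¹)
    X + J → L (k = 0.0280 M⁻¹ s⁻¹)
    X + G → Z (k = 8.80 × 10⁻⁴ M⁻¹ s⁻¹)
    J + G → E (k = 0.00380 M⁻¹ s⁻¹)
    X + D → Q (k = 0.0190 M⁻¹ s⁻¹)

South-east had nearly come to rest by 6.00 h, with J at 0.016% of its charge and L at 1.87%. Its Q of 24.5% makes a 75.5% and R 71.0%, and ten times the time took G from 68.0% to 69.9%. South had not come to rest: its Q of 52.8% gives R = 14.4%, and over ten times the time its J went from 4.79% to 0% and its G from 16.8% to 14.2%. In north-east a was 12.6%, under e, and G went from 0.497% to 0% with J still at 68.5% of its charge.

All runs were generated by integration for an exercise, noise included.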